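**Assumption:** Diffractaic acid has no stereocentre or other stereogenic element. The "single enantiomer" is therefore the one achiral compound drawn, and there is no stereochemistry to set.

## Retrosynthetic overview
- Both benzene rings are bought ready-made in one bulk fragrance chemical, methyl atratate 1. No ring is formed at any stage.
- A-ring: 1 is O-methylated twice (ester 2) and the ester is cleaved to give 2,4-dimethoxy-3,6-dimethylbenzoic acid 3.
- B-ring: ester cleavage of 1 alone gives the free 2,4-dihydroxy-3,6-dimethylbenzoic acid 4.
- The key disconnection, made last, is the depside aryl-ester C–O bond. The acyl carbon of 3 (as chloride 5) is joined to O-4 of unprotected 4.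
- The COOH/2-OH pair of 4 is held in the flask as spiroborate 6. Acylation gives 7, and acid release gives target 8.

## Route

**Step 1**
Reactants: 1 methyl 2,4-dihydroxy-3,6-dimethylbenzoate (methyl atratate)
Product: 3 2,4-dimethoxy-3,6-dimethylbenzoic acid, via dimethoxy methyl ester 2 (not isolated)
Conditions: MeI (3 equiv), K2CO3 (3 equiv), DMSO, 40 °C, 8 h; N2 purge; then KOH (6 equiv), H2O, 95 °C, 6 h; aq HCl to pH 2, 0 °C, filter
Reagents that add atoms: methyl iodide, CI; potassium hydroxide, [K+].[OH-]
Why: Williamson O-methylation in a dipolar aprotic solvent alkylates both phenoxides (including the chelated, flanked 2-OH), and poorly solvated hydroxide in hot aqueous DMSO then forces the BAc2 saponification of the di-ortho-substituted ester in the same pot, with no decarboxylation risk because no free phenol is left; no stereocentre is formed.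

**Step 2**
Reactants: 1 methyl 2,4-dihydroxy-3,6-dimethylbenzoate (methyl atratate)
Product: 4 2,4-dihydroxy-3,6-dimethylbenzoic acid
Conditions: conc. H2SO4, 0 °C → rt, 2 h; pour onto ice, filter cold
Reagents that add atoms: water, O
Why: AAc1 ester hydrolysis, in which the di-ortho-substituted, donor-rich benzoate ionises in conc. H2SO4 to its acylium ion (whose charge also deactivates the ring toward sulfonation) and ice water captures it as the acid, so the heat and base that decarboxylate β-resorcylic acids are avoided; no stereocentre is formed.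

**Step 3**
Reactants: 3 2,4-dimethoxy-3,6-dimethylbenzoic acid; 4 2,4-dihydroxy-3,6-dimethylbenzoic acid
Product: 8 diffractaic acid, via aroyl chloride 5 (not isolated), via spiroborate salt 6 (not isolated), via diacylated spiroborate salt 7 (not isolated)
Conditions: (a) 3 (1.05 equiv), (COCl)2 (1.3 equiv), cat. DMF, CH2Cl2, 0 °C → rt, evaporate; (b) 4 (1.0 equiv), B(OH)3 (0.50 equiv), Et3N (0.50 equiv), MeCN–toluene, azeotropic drying ≤40 °C, 4 Å MS; (c) a + b, Et3N (1.3 equiv), DMAP (10 mol %), CH2Cl2–MeCN, 0 °C → rt, 6 h; (d) 1 M HCl–EtOAc, rt, 1 h; recrystallise from acetone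
Reagents that add atoms: oxalyl chloride, ClC(=O)C(=O)Cl (Cl of 5); boric acid, OB(O)O (B of 6 and 7); triethylamine, CCN(CC)CC (cation of 6 and 7); no atom of these three stays in 8
Why: Proposed new method: boron-templated, protecting-group-free depside esterification. Half an equivalent of boric acid chelates the salicylate unit (COOH plus 2-OH) of two molecules of 4 into a tetrahedral, anionic, coordinatively saturated bis(salicylato)borate 6 (racemic at the spiro boron, which is irrelevant because boron is removed). No free carboxylate is then left to form mixed anhydrides or to self-condense, and the B–O–C=O carbonyl is not Lewis-acid activated. The only nucleophile remaining is the C4–OH, which attacks the N-acylpyridinium/acylium-like species from the readily ionising, donor-rich, di-ortho-substituted chloride 5 to form the aryl-ester C–O bond on both ligands (7). Dilute acid then hydrolyses only the B–O bonds, and partition of boric acid into water and of 8 into EtOAc drives the release. The closest known reaction types are borate/borax masking of catechols and cis-diols during selective alkylation or acylation, the ready formation of bis(salicylato)borate salts, and the DMAP-catalysed acyl chloride esterification of benzyl-protected depside B-rings; a spiroborate has not been used as an in-flask mask for acylating an unprotected β-resorcylic acid.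

## Compound list
1 | methyl 2,4-dihydroxy-3,6-dimethylbenzoate (methyl atratate) | COC(=O)c1c(C)cc(O)c(C)c1O | starting material
2 | methyl 2,4-dimethoxy-3,6-dimethylbenzoate | COC(=O)c1c(C)cc(OC)c(C)c1OC | intermediate (not isolated)
3 | 2,4-dimethoxy-3,6-dimethylbenzoic acid | COc1cc(C)c(C(=O)O)c(OC)c1C | intermediate
4 | 2,4-dihydroxy-3,6-dimethylbenzoic acid | OC(=O)c1c(C)cc(O)c(C)c1O | intermediate
5 | 2,4-dimethoxy-3,6-dimethylbenzoyl chloride | COc1cc(C)c(C(=O)Cl)c(OC)c1C | intermediate (not isolated)
6 | triethylammonium bis[4-hydroxy-3,6-dimethylsalicylato(2−)-O1,O2]borate (spiroborate, racemic at B) | CC[NH+](CC)CC.[B-]12(OC(=O)c3c(C)cc(O)c(C)c3O1)OC(=O)c1c(C)cc(O)c(C)c1O2 | intermediate (not isolated)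
7 | triethylammonium spiroborate of two diffractaic acid units (both 4-OH groups of 6 carrying the 2,4-dimethoxy-3,6-dimethylbenzoyl group, racemic at B) | CC[NH+](CC)CC.[B-]12(OC(=O)c3c(C)cc(OC(=O)c4c(C)cc(OC)c(C)c4OC)c(C)c3O1)OC(=O)c1c(C)cc(OC(=O)c3c(C)cc(OC)c(C)c3OC)c(C)c1O2 | intermediate (not isolated)
8 | diffractaic acid, 4-[(2,4-dimethoxy-3,6-dimethylbenzoyl)oxy]-2-hydroxy-3,6-dimethylbenzoic acid (achiral) | COc1cc(C)c(C(=O)Oc2cc(C)c(C(=O)O)c(O)c2C)c(OC)c1C | target

## Step count and risks
Total step count: 3. Longest linear sequence: 2 (1 → 3 → 8 or 1 → 4 → 8).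

**Highest risk: step 3, the proposed new step.**
- The spiroborate may form incompletely or exchange ligands under the acylation conditions. Free carboxylate would then give mixed anhydrides and B–B self-condensation, and release from boron could also be slow.
- The fallback is known chemistry. It sets out from 4 (with 3 as partner) and comes back to the route at 8.
- Compound 4 is O-alkylated at the carboxylate only (BnBr, KHCO3, DMF, rt) to benzyl 2,4-dihydroxy-3,6-dimethylbenzoate F1.
- F1 is condensed with 3 by trifluoroacetic anhydride in toluene at rt. Only the unchelated 4-OH reacts, giving benzyl diffractaate F2.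
- Hydrogenolysis (H2, 10 % Pd/C, EtOAc) then gives 8.

**Second: step 2.**
- Ring sulfonation in H2SO4, or protodecarboxylation on the quench, may erode the yield of 4.
- The fallback sets out from 1 and comes back at 4. It removes the free phenols before the ester is touched.
- Compound 1 is dibenzylated (BnBr, K2CO3, DMF, 60 °C) to methyl 2,4-bis(benzyloxy)-3,6-dimethylbenzoate F3.
- F3 is saponified (KOH, aqueous DMSO, 95 °C) to 2,4-bis(benzyloxy)-3,6-dimethylbenzoic acid F4.
- F4 is hydrogenolysed (H2, Pd/C, EtOAc, rt) to 4 under neutral, cold conditions.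

**Third: step 1.**
- The hindered ester 2 may resist hydroxide, or the one-pot sequence may stall.
- The fallback sets out from 2, isolated by aqueous work-up after the methylation stage, and comes back at 3. It replaces acyl substitution by a redox detour.
- LiAlH4 (THF, reflux) gives (2,4-dimethoxy-3,6-dimethylphenyl)methanol F5.
- MnO2 (CH2Cl2, rt) gives 2,4-dimethoxy-3,6-dimethylbenzaldehyde F6.
- Pinnick oxidation (NaClO2, NaH2PO4, 2-methyl-2-butene, t-BuOH–H2O) gives 3.

## Further compounds
F1 | step 3 | benzyl 2,4-dihydroxy-3,6-dimethylbenzoate | O=C(OCc1ccccc1)c1c(C)cc(O)c(C)c1O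
F2 | step 3 | benzyl diffractaate (benzyl 4-[(2,4-dimethoxy-3,6-dimethylbenzoyl)oxy]-2-hydroxy-3,6-dimethylbenzoate) | COc1cc(C)c(C(=O)Oc2cc(C)c(C(=O)OCc3ccccc3)c(O)c2C)c(OC)c1C
F3 | step 2 | methyl 2,4-bis(benzyloxy)-3,6-dimethylbenzoate | COC(=O)c1c(C)cc(OCc2ccccc2)c(C)c1OCc1ccccc1
F4 | step 2 | 2,4-bis(benzyloxy)-3,6-dimethylbenzoic acid | OC(=O)c1c(C)cc(OCc2ccccc2)c(C)c1OCc1ccccc1
F5 | step 1 | (2,4-dimethoxy-3,6-dimethylphenyl)methanol | OCc1c(C)cc(OC)c(C)c1OC
F6 | step 1 | 2,4-dimethoxy-3,6-dimethylbenzaldehyde | O=Cc1c(C)cc(OC)c(C)c1OC
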